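**Plan**

1. Rings: A = 3,5-dihydroxyphenoxy on B-C1; B carries the C-linked ring B′; C = 2,6-dihydroxy-1,4-dioxy ring on B-C4; D = tris(aryloxy) ring; E/E′ and F/F′ = the two biaryl units on D. Rings B, E and F share one pattern: oxygen on C1, C2, C4 and C6, a symmetric trioxyphenyl ring on C5, hydrogen on C3. A squarate-derived 2-aryl-3-methoxy-4-oxy-4-(1-methoxyvinyl)cyclobutenone delivers exactly this pattern on thermal ring expansion.
2. Cuts, in retrosynthetic order: the 22 O–CH3 bonds; the C–O–D ether (ring-C boronic acid 19 + ring-D phenol 25); the C–B bond on ring C; the A–O–B ether; the B–O–C ether; in 25 the D-C1 oxygen (from a formyl group) and the two D–O–E/F ethers.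
3. All three biaryl phenol units come from one phenol, 12. Its ring is closed by the C3–C4 bond from cyclobutenone 9, which is assembled from 1,3,5-trimethoxybenzene, dimethyl squarate and methyl vinyl ether.
4. Forward: aryllithium + squarate, acid to the dione, methoxyvinyllithium addition with MOM trapping, then thermolysis to 12 (C4–OH free, C1–OMOM). One part of 12 receives ring C, ring A and a boron on ring C. Two parts are methylated, unmasked, joined to ring D by double SNAr and oxidised to phenol 25.
5. The fragments are united by Chan–Lam coupling and all methyl ethers are cleaved with BBr3.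
6. Stereochemistry: the target has no stereocentre, and its biaryl axes are not stereogenic because each C-linked ring is symmetric. The racemic carbinol carbon of 4 and 9 becomes sp2 in step 4.

Key step: step 4

Remark: 2-iodo-1,3-dimethoxybenzene, 3,5-dimethoxyphenylboronic acid and 2,6-difluoro-4-methoxybenzaldehyde are taken as purchased building blocks; phenol 12 is made once and divided between steps 5 and 9.

**Route**

Step 1
Reactants: 1 1,3,5-trimethoxybenzene; 2 dimethyl squarate
Product: 4 4-hydroxy-2,3-dimethoxy-4-(2,4,6-trimethoxyphenyl)cyclobut-2-en-1-one (racemic), via 2,4,6-trimethoxyphenyllithium 3 (not isolated)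
Conditions: n-BuLi, THF, 0 °C to rt; then add to 2, THF, −78 °C; aq. NH4Cl
Reagents that add atoms: none
Why: Directed ortho-lithiation between two methoxy groups followed by 1,2-addition of the aryllithium to one squarate carbonyl at low temperature is the standard entry to 4-aryl-4-hydroxycyclobutenones, and the hindered B–B′ bond is thereby made as a simple carbonyl addition; the carbinol centre forms racemic.

Step 2
Reactants: 4 4-hydroxy-2,3-dimethoxy-4-(2,4,6-trimethoxyphenyl)cyclobut-2-en-1-one
Product: 5 3-methoxy-4-(2,4,6-trimethoxyphenyl)cyclobut-3-ene-1,2-dione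
Conditions: conc. HCl (cat.), CH2Cl2, rt
Reagents that add atoms: water, O
Why: Acid ionises the aryl-stabilised allylic carbinol, water re-enters at the distal methoxy-bearing carbon and methanol is lost, the usual acid-promoted rearrangement of squarate adducts to 3-alkoxy-4-arylcyclobutenediones.

Step 3
Reactants: 5 3-methoxy-4-(2,4,6-trimethoxyphenyl)cyclobut-3-ene-1,2-dione; 6 methyl vinyl ether
Product: 9 3-methoxy-4-(methoxymethoxy)-4-(1-methoxyvinyl)-2-(2,4,6-trimethoxyphenyl)cyclobut-2-en-1-one (racemic), via 1-methoxyvinyllithium 7 (not isolated), via lithium cyclobutenolate 8 (not isolated)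
Conditions: 6, t-BuLi, THF, −78 to 0 °C; then 5, −78 °C; then MOMCl, −78 to 0 °C
Reagents that add atoms: chloromethyl methyl ether (MOMCl), COCCl
Why: The α-alkoxyvinyllithium should add 1,2 to the ketone-like carbonyl beside the methoxy-bearing carbon (the other carbonyl is a vinylogous ester shielded by the aryl ring), and the lithium alkoxide is O-alkylated by the reactive chloromethyl ether (Williamson-type trapping); the MOM group is chosen over a silyl group because it survives the basic, fluoride-free and fluoride-forming couplings that follow, and the product is racemic.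

Step 4
Reactants: 9 3-methoxy-4-(methoxymethoxy)-4-(1-methoxyvinyl)-2-(2,4,6-trimethoxyphenyl)cyclobut-2-en-1-one
Product: 12 3,5-dimethoxy-4-(methoxymethoxy)-2-(2,4,6-trimethoxyphenyl)phenol, via dienylketene 10 (not isolated), via cyclohexa-2,4-dienone 11 (not isolated)
Conditions: PhMe (degassed), 110 °C, Ar
Reagents that add atoms: none
Why: Heating should open the cyclobutenone in a four-electron conrotatory electrocyclic ring opening to the (3Z)-dienylketene 10, whose ketene carbon and terminal CH2 then bond in a six-electron disrotatory electrocyclisation to dienone 11, which enolises to the phenol; this is the Moore rearrangement of 4-alkenyl-4-oxycyclobutenones. The single ring that closes, the six-membered carbocycle that becomes ring B (and, in other portions, rings E and F), is formed by that 6π electrocyclic closure, which makes the C3–C4 bond in the ring numbering of the target. No stereocentre is created, and the racemic carbinol carbon of 9 ends as the sp2 carbon C1. The step needs torquoselectivity: the donor methoxymethoxy group on the carbinol carbon rotates outward, so the methoxyvinyl group turns inward toward the ketene and no other π-substituent competes. The substitution pattern was fixed by the site of addition in step 3, so the ketene oxygen emerges as the free C4 hydroxyl next to ring B′ and the carbinol oxygen as the C1 MOM ether between two methoxy groups, which differentiates the two ether sites.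

Step 5
Reactants: 12 3,5-dimethoxy-4-(methoxymethoxy)-2-(2,4,6-trimethoxyphenyl)phenol; 13 2-iodo-1,3-dimethoxybenzene
Product: 14 1-(2,6-dimethoxyphenoxy)-3,5-dimethoxy-4-(methoxymethoxy)-2-(2,4,6-trimethoxyphenyl)benzene
Conditions: CuI (cat.), picolinic acid, K3PO4, DMSO, 100 °C, Ar
Reagents that add atoms: none
Why: Ullmann-type copper-catalysed C–O coupling with a picolinate ligand is suited to ortho-substituted partners, 2-halo-1,3-dimethoxyarenes are the classical electrophiles for phlorethol ether bonds, and the MOM ether is inert to phosphate base.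

Step 6
Reactants: 14 1-(2,6-dimethoxyphenoxy)-3,5-dimethoxy-4-(methoxymethoxy)-2-(2,4,6-trimethoxyphenyl)benzene
Product: 15 4-(2,6-dimethoxyphenoxy)-2,6-dimethoxy-3-(2,4,6-trimethoxyphenyl)phenol
Conditions: HCl (cat.), MeOH, 50 °C
Reagents that add atoms: none
Why: Acid-catalysed acetal exchange cleaves the aryl MOM ether while the solvent traps the methoxymethyl cation as dimethoxymethane, so the electron-rich rings are not alkylated and methyl and diaryl ethers stay intact.

Step 7
Reactants: 15 4-(2,6-dimethoxyphenoxy)-2,6-dimethoxy-3-(2,4,6-trimethoxyphenyl)phenol; 16 3,5-dimethoxyphenylboronic acid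
Product: 17 1-(2,6-dimethoxyphenoxy)-4-(3,5-dimethoxyphenoxy)-3,5-dimethoxy-2-(2,4,6-trimethoxyphenyl)benzene
Conditions: Cu(OAc)2, pyridine, 4 Å MS, CH2Cl2, air, rt
Reagents that add atoms: none
Why: Chan–Lam oxidative C–O coupling at room temperature accepts phenols with two ortho substituents when the arylboronic acid is unhindered and can be used in excess, as here for ring A.

Step 8
Reactants: 17 1-(2,6-dimethoxyphenoxy)-4-(3,5-dimethoxyphenoxy)-3,5-dimethoxy-2-(2,4,6-trimethoxyphenyl)benzene
Product: 19 {4-[4-(3,5-dimethoxyphenoxy)-3,5-dimethoxy-2-(2,4,6-trimethoxyphenyl)phenoxy]-3,5-dimethoxyphenyl}boronic acid, via pinacol boronate 18 (not isolated)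
Conditions: [Ir(OMe)(cod)]2 (cat.), dtbpy, B2pin2, THF, 80 °C; then NaIO4, aq. NH4OAc, rt
Reagents that add atoms: bis(pinacolato)diboron, CC1(C)OB(OC1(C)C)B1OC(C)(C)C(C)(C)O1; water, O
Why: Iridium-catalysed C–H borylation is sterically controlled and the only aromatic C–H of 17 without an ortho substituent is C4 of ring C (every other ring hydrogen lies between two oxygen substituents or beside a methoxy group), and periodate cleavage of pinacol then frees the boronic acid.

Step 9
Reactants: 12 3,5-dimethoxy-4-(methoxymethoxy)-2-(2,4,6-trimethoxyphenyl)phenol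
Product: 20 1,3,5-trimethoxy-2-(methoxymethoxy)-4-(2,4,6-trimethoxyphenyl)benzene
Conditions: MeI, K2CO3, acetone, reflux
Reagents that add atoms: iodomethane, CI
Why: Williamson O-methylation of the only free phenol, with the MOM ether stable to carbonate, turns the ketene-derived oxygen into the C4 methyl ether needed for rings E and F.

Step 10
Reactants: 20 1,3,5-trimethoxy-2-(methoxymethoxy)-4-(2,4,6-trimethoxyphenyl)benzene
Product: 21 2,4,6-trimethoxy-3-(2,4,6-trimethoxyphenyl)phenol
Conditions: HCl (cat.), MeOH, 50 °C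
Reagents that add atoms: none
Why: The same acid-catalysed acetal exchange as in step 6 unmasks the C1 phenol of the E–E′ (F–F′) unit without touching the methyl ethers.

Step 11
Reactants: 21 2,4,6-trimethoxy-3-(2,4,6-trimethoxyphenyl)phenol (2 equiv); 22 2,6-difluoro-4-methoxybenzaldehyde
Product: 23 4-methoxy-2,6-bis[2,4,6-trimethoxy-3-(2,4,6-trimethoxyphenyl)phenoxy]benzaldehyde
Conditions: Cs2CO3, DMSO, 120 °C, Ar
Reagents that add atoms: none
Why: Two-fold nucleophilic aromatic substitution is possible because both fluorines are ortho to the formyl group, the 4-methoxy group is meta to the reacting carbons, attack on an aryl fluoride tolerates the 2,6-dimethoxyphenoxide, and the non-enolisable aldehyde survives carbonate.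

Step 12
Reactants: 23 4-methoxy-2,6-bis[2,4,6-trimethoxy-3-(2,4,6-trimethoxyphenyl)phenoxy]benzaldehyde
Product: 25 4-methoxy-2,6-bis[2,4,6-trimethoxy-3-(2,4,6-trimethoxyphenyl)phenoxy]phenol, via aryl formate 24 (not isolated)
Conditions: mCPBA, CH2Cl2, 0 °C to rt; then K2CO3 (cat.), MeOH, rt
Reagents that add atoms: 3-chloroperbenzoic acid (mCPBA), OOC(=O)c1cccc(Cl)c1
Why: Baeyer–Villiger (Dakin-type) oxidation of a 2,4,6-trioxygenated benzaldehyde proceeds with migration of the electron-rich aryl group, and mild methanolysis of the formate gives the ring-D phenol.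

Step 13
Reactants: 25 4-methoxy-2,6-bis[2,4,6-trimethoxy-3-(2,4,6-trimethoxyphenyl)phenoxy]phenol; 19 {4-[4-(3,5-dimethoxyphenoxy)-3,5-dimethoxy-2-(2,4,6-trimethoxyphenyl)phenoxy]-3,5-dimethoxyphenyl}boronic acid
Product: 26 docosa-O-methyl ether of the target (all 22 hydroxyl groups as methyl ethers)
Conditions: Cu(OAc)2, pyridine, Et3N, 4 Å MS, CH2Cl2, O2, rt
Reagents that add atoms: none
Why: Chan–Lam coupling places the hindered partner on the phenol side, where two ortho substituents are tolerated, and the boron on the unhindered C4 of ring C, so the C–O–D ether should form under the same mild oxidative conditions as in step 7.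

Step 14
Reactants: 26 docosa-O-methyl ether of the target
Product: 27 CNP0117322.0 (target)
Conditions: BBr3 (excess), CH2Cl2, −78 °C to rt; then ice-water
Reagents that add atoms: none
Why: Lewis-acid ether cleavage with BBr3 (boron coordinates each methoxy oxygen and bromide attacks the methyl carbon) removes all aryl methyl ethers while the sp2 C–O bonds of the diaryl ethers and the biaryl bonds are inert.

**Compound list**

1 | 1,3,5-trimethoxybenzene | COc1cc(OC)cc(OC)c1 | starting material
2 | dimethyl squarate | COC1=C(OC)C(=O)C1=O | starting material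
3 | 2,4,6-trimethoxyphenyllithium | [Li]c1c(OC)cc(OC)cc1OC | intermediate
4 | 4-hydroxy-2,3-dimethoxy-4-(2,4,6-trimethoxyphenyl)cyclobut-2-en-1-one (racemic) | O=C1C(OC)=C(OC)C1(O)c1c(OC)cc(OC)cc1OC | intermediate
5 | 3-methoxy-4-(2,4,6-trimethoxyphenyl)cyclobut-3-ene-1,2-dione | COC1=C(c2c(OC)cc(OC)cc2OC)C(=O)C1=O | intermediate
6 | methyl vinyl ether | COC=C | starting material
7 | 1-methoxyvinyllithium | [Li]C(OC)=C | intermediate
8 | lithium 2-methoxy-1-(1-methoxyvinyl)-4-oxo-3-(2,4,6-trimethoxyphenyl)cyclobut-2-en-1-olate (racemic) | [Li]OC1(C(OC)=C)C(OC)=C(c2c(OC)cc(OC)cc2OC)C1=O | intermediate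
9 | 3-methoxy-4-(methoxymethoxy)-4-(1-methoxyvinyl)-2-(2,4,6-trimethoxyphenyl)cyclobut-2-en-1-one (racemic) | COCOC1(C(OC)=C)C(OC)=C(c2c(OC)cc(OC)cc2OC)C1=O | intermediate
10 | (3Z)-3,5-dimethoxy-4-(methoxymethoxy)-2-(2,4,6-trimethoxyphenyl)hexa-1,3,5-trien-1-one | O=C=C(c1c(OC)cc(OC)cc1OC)/C(OC)=C(OCOC)\C(OC)=C | intermediate
11 | 3,5-dimethoxy-4-(methoxymethoxy)-2-(2,4,6-trimethoxyphenyl)cyclohexa-2,4-dien-1-one | O=C1CC(OC)=C(OCOC)C(OC)=C1c1c(OC)cc(OC)cc1OC | intermediate
12 | 3,5-dimethoxy-4-(methoxymethoxy)-2-(2,4,6-trimethoxyphenyl)phenol | Oc1cc(OC)c(OCOC)c(OC)c1-c1c(OC)cc(OC)cc1OC | intermediate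
13 | 2-iodo-1,3-dimethoxybenzene | COc1cccc(OC)c1I | starting material
14 | 1-(2,6-dimethoxyphenoxy)-3,5-dimethoxy-4-(methoxymethoxy)-2-(2,4,6-trimethoxyphenyl)benzene | COc1cccc(OC)c1Oc1cc(OC)c(OCOC)c(OC)c1-c1c(OC)cc(OC)cc1OC | intermediate
15 | 4-(2,6-dimethoxyphenoxy)-2,6-dimethoxy-3-(2,4,6-trimethoxyphenyl)phenol | COc1cccc(OC)c1Oc1cc(OC)c(O)c(OC)c1-c1c(OC)cc(OC)cc1OC | intermediate
16 | 3,5-dimethoxyphenylboronic acid | COc1cc(OC)cc(B(O)O)c1 | starting material
17 | 1-(2,6-dimethoxyphenoxy)-4-(3,5-dimethoxyphenoxy)-3,5-dimethoxy-2-(2,4,6-trimethoxyphenyl)benzene | COc1cc(OC)cc(Oc2c(OC)cc(Oc3c(OC)cccc3OC)c(-c3c(OC)cc(OC)cc3OC)c2OC)c1 | intermediate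
18 | 2-{4-[4-(3,5-dimethoxyphenoxy)-3,5-dimethoxy-2-(2,4,6-trimethoxyphenyl)phenoxy]-3,5-dimethoxyphenyl}-4,4,5,5-tetramethyl-1,3,2-dioxaborolane | COc1cc(B2OC(C)(C)C(C)(C)O2)cc(OC)c1Oc1cc(OC)c(Oc2cc(OC)cc(OC)c2)c(OC)c1-c1c(OC)cc(OC)cc1OC | intermediate
19 | {4-[4-(3,5-dimethoxyphenoxy)-3,5-dimethoxy-2-(2,4,6-trimethoxyphenyl)phenoxy]-3,5-dimethoxyphenyl}boronic acid | COc1cc(B(O)O)cc(OC)c1Oc1cc(OC)c(Oc2cc(OC)cc(OC)c2)c(OC)c1-c1c(OC)cc(OC)cc1OC | intermediate
20 | 1,3,5-trimethoxy-2-(methoxymethoxy)-4-(2,4,6-trimethoxyphenyl)benzene | COCOc1c(OC)cc(OC)c(-c2c(OC)cc(OC)cc2OC)c1OC | intermediate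
21 | 2,4,6-trimethoxy-3-(2,4,6-trimethoxyphenyl)phenol | Oc1c(OC)cc(OC)c(-c2c(OC)cc(OC)cc2OC)c1OC | intermediate
22 | 2,6-difluoro-4-methoxybenzaldehyde | COc1cc(F)c(C=O)c(F)c1 | starting material
23 | 4-methoxy-2,6-bis[2,4,6-trimethoxy-3-(2,4,6-trimethoxyphenyl)phenoxy]benzaldehyde | COc1cc(Oc2c(OC)cc(OC)c(-c3c(OC)cc(OC)cc3OC)c2OC)c(C=O)c(Oc2c(OC)cc(OC)c(-c3c(OC)cc(OC)cc3OC)c2OC)c1 | intermediate
24 | 4-methoxy-2,6-bis[2,4,6-trimethoxy-3-(2,4,6-trimethoxyphenyl)phenoxy]phenyl formate | COc1cc(Oc2c(OC)cc(OC)c(-c3c(OC)cc(OC)cc3OC)c2OC)c(OC=O)c(Oc2c(OC)cc(OC)c(-c3c(OC)cc(OC)cc3OC)c2OC)c1 | intermediate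
25 | 4-methoxy-2,6-bis[2,4,6-trimethoxy-3-(2,4,6-trimethoxyphenyl)phenoxy]phenol | COc1cc(Oc2c(OC)cc(OC)c(-c3c(OC)cc(OC)cc3OC)c2OC)c(O)c(Oc2c(OC)cc(OC)c(-c3c(OC)cc(OC)cc3OC)c2OC)c1 | intermediate
26 | docosa-O-methyl ether of the target | COc1cc(OC)cc(Oc2c(OC)cc(Oc3c(OC)cc(Oc4c(Oc5c(OC)cc(OC)c(-c6c(OC)cc(OC)cc6OC)c5OC)cc(OC)cc4Oc4c(OC)cc(OC)c(-c5c(OC)cc(OC)cc5OC)c4OC)cc3OC)c(-c3c(OC)cc(OC)cc3OC)c2OC)c1 | intermediate
27 | CNP0117322.0 | Oc1cc(O)cc(Oc2c(O)cc(Oc3c(O)cc(Oc4c(Oc5c(O)cc(O)c(-c6c(O)cc(O)cc6O)c5O)cc(O)cc4Oc4c(O)cc(O)c(-c5c(O)cc(O)cc5O)c4O)cc3O)c(-c3c(O)cc(O)cc3O)c2O)c1 | target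

**Step count and risks**

Total steps: 14. Longest linear sequence: 10 steps (steps 1–4, 5–8, 13, 14; the branch through steps 9–12 is equally long).

Steps most likely to fail:

Step 14. Cleavage of 22 methyl ethers may stall at partly methylated stages as boron phenoxides precipitate, and the free polyphenol may be lost to air oxidation and irreversible adsorption during aqueous work-up and chromatography. The fallback sets out from 26 and replaces direct isolation by a derivatise, purify and release sequence. After the BBr3 treatment the quenched, evaporated crude is peracetylated (Ac2O, pyridine, DMAP, rt) to the docosaacetate F1. F1 should be air-stable and chromatographable on silica, so under-demethylated acetates can be separated and resubmitted. Acid-catalysed methanolysis of F1 (HCl generated from AcCl in degassed MeOH, rt) then gives only volatile by-products and returns to the route at 27.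

Step 13. C–O bond formation at a phenoxide flanked by two aryloxy groups may be slow enough that protodeboronation and homocoupling of the precious boronic acid, and oxidative degradation of the hydroquinone-type phenol, outrun the coupling. The fallback sets out from 19. Copper-catalysed iododeboronation (CuI, 1,10-phenanthroline, KI, MeOH–H2O, air, 80 °C) involves no electrophilic iodine and so spares the electron-rich rings; it should give 1-(4-iodo-2,6-dimethoxyphenoxy)-4-(3,5-dimethoxyphenoxy)-3,5-dimethoxy-2-(2,4,6-trimethoxyphenyl)benzene F2. A non-oxidative Ullmann coupling of F2 with phenol 25 (CuI, picolinic acid, K3PO4, DMSO, 100 °C, Ar), run with near-equimolar partners, returns to the route at 26.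

Step 5. Copper insertion and C–O bond formation at an iodide flanked by two methoxy groups, with a phenoxide that carries an ortho aryl ring, may be so slow that reductive deiodination and oxidative decomposition of the electron-rich phenol dominate. The fallback sets out from 12. Nucleophilic aromatic substitution on 4-fluoro-3,5-dimethoxybenzaldehyde (K2CO3, DMF, 120 °C) is activated by the para formyl group and is less sensitive to the flanking methoxy groups; it should give 4-[3,5-dimethoxy-4-(methoxymethoxy)-2-(2,4,6-trimethoxyphenyl)phenoxy]-3,5-dimethoxybenzaldehyde F3. Catalytic Tsuji–Wilkinson-type decarbonylation of F3 (RhCl3·3H2O, dppp, diglyme, 160 °C) removes the formyl group and returns to the route at 14.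

**Further compounds**

F1 | step 14 | docosaacetate of the target (all 22 hydroxyl groups as acetates) | CC(=O)Oc1cc(OC(C)=O)cc(Oc2c(OC(C)=O)cc(Oc3c(OC(C)=O)cc(Oc4c(Oc5c(OC(C)=O)cc(OC(C)=O)c(-c6c(OC(C)=O)cc(OC(C)=O)cc6OC(C)=O)c5OC(C)=O)cc(OC(C)=O)cc4Oc4c(OC(C)=O)cc(OC(C)=O)c(-c5c(OC(C)=O)cc(OC(C)=O)cc5OC(C)=O)c4OC(C)=O)cc3OC(C)=O)c(-c3c(OC(C)=O)cc(OC(C)=O)cc3OC(C)=O)c2OC(C)=O)c1
F2 | step 13 | 1-(4-iodo-2,6-dimethoxyphenoxy)-4-(3,5-dimethoxyphenoxy)-3,5-dimethoxy-2-(2,4,6-trimethoxyphenyl)benzene | COc1cc(I)cc(OC)c1Oc1cc(OC)c(Oc2cc(OC)cc(OC)c2)c(OC)c1-c1c(OC)cc(OC)cc1OC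
F3 | step 5 | 4-[3,5-dimethoxy-4-(methoxymethoxy)-2-(2,4,6-trimethoxyphenyl)phenoxy]-3,5-dimethoxybenzaldehyde | COc1cc(C=O)cc(OC)c1Oc1cc(OC)c(OCOC)c(OC)c1-c1c(OC)cc(OC)cc1OC
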